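## Structural features

Atom labels follow the order of the ring carbons in the target (C1 to C11; C15 is the acetoxymethyl carbon on C1) and are kept for every intermediate. The target is a C15 triacetate built on a nortricyclane: C6 is the apex, C1, C7 and C11 are the three spokes, and C8–C9–C10 is the cyclopropane. The cage shares the C1–C6 bond with a cyclohexane, ring A (C1–C6). Three fully substituted carbons stand in a row (C5 with its gem-dimethyl group, C6, and C1 bearing C15), and a fourth, C10, carries the methyl group on the cyclopropane. There are eight stereocentres (C1, C3, C4, C6, C8, C9, C10, C11). On ring A, C15, O3 and O4 all lie on one face, with O3 axial and 1,3-cis to C15 and O4 equatorial beside the gem-dimethyl carbon. The C11 acetoxy group points to the C7 side of the cage. The fragile points are the C3 acetate next to a free cis hydroxyl at C4 (acyl migration), the cyclopropane, and the cyclopropylcarbinyl C11–O bond, which ionises easily. The real difficulty is the cage with its contiguous quaternary carbons, its fixed sense relative to ring A, and the C11 configuration. The key step exploits the fact that cutting C8–C9 leaves C9 homoallylic to a C7=C8 double bond in a norbornene (bridgeheads C6 and C10, C11 as the one-carbon bridge) that a Diels–Alder reaction can assemble.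

## Logic of the disconnections

**37 from 36.** No skeletal bond is cut, only the O4–benzyl bond. O4 must end free beside an acetate that would migrate under basic or strongly acidic unmasking, so an oxidatively removable ether is carried from the start. This avoids any late differentiation of the cis 3,4-diol. The demand is that the ether survives Lewis acid, hydride and buffered acetic acid over twenty steps.

**36 from 35 from 34.** Three acyl–oxygen bonds are cut, and then O15 and O3 are joined as one lactone (C15(=O)–O3). The lactone locks the cis-1,3 pair and keeps both oxygens non-nucleophilic while cations are generated nearby. 34 is thereby left with a single exposed functional group. The forward steps must open the lactone reductively and then acetylate the axial O3 and the flanked C11 hydroxyl completely.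

**34 from 33, 32, 31 and 30.** The C11–O bond is cut with inversion, back to a ketone and then a ketal. Hydride can reach C11 only from the C7 side and gives the wrong epimer; a nucleophile entering the cyclopropylcarbinyl cation from that same open side gives the right one. The C11 stereocentre disappears in 30. The solvolysis must capture at C11 without opening the cyclopropane.

**30 from 29.** C8–C9 is cut, the C7 hydrogen is returned as a C7=C8 double bond, and C9 receives an exo leaving group. This turns the nortricyclane into a norbornene, which is a Diels–Alder product. One ring and two stereocentres are removed. The forward step needs the leaving group anti to the alkene and hydride capture at C7.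

**29 from 27 from 26.** Only S–O and acyl–O bonds change. The C9 oxygen travels through the cycloaddition as an enol acetate and becomes the sulfonate afterwards. The demands are deacetylation without retro-aldol opening and sulfonylation of a crowded exo alcohol.

**26 from 25 from 23.** C1–C6 and C9–C10 are cut (Diels–Alder), then the C6=C7 double bond is traced back to a C7 hydroxyl. Both bridgeheads, the vicinal quaternary pair C1/C6 and the C9 oxygen arise in one step. The quaternary ketal carbon C11 blocks 1,5-hydrogen shifts in the diene, and the lactone tether forces C15 cis to O3. The tetracycle reduces to a butyrolactone joined to a cyclopentenol. The forward step must close through the tether-exo, carbonyl-endo mode from an E enol acetate.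

**23 from 22 from 21.** The enol O–acyl bond and then C1–C9 (the formyl carbon) are cut. This removes the dienophile and leaves a plain lactone. The lactone α-position must be the only enolisable site, which is why C11 is already a ketal.

**21 from 19 from 18.** The two C11–OMe bonds are cut, then C6–C7, which is the bond made in a Piancatelli rearrangement. The carbocycle with its methyl group at C10 reduces to a 3-methylfuran on a carbinol carbon. The furfuryl cation must rearrange and not fragment, and the hindered enone must be ketalised without moving the double bond.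

**18 from 17, 16, and 13 with 14.** C6–C11 is cut between an acyl carbon and a furyl anion, and the C15 lactone is exchanged for a C6 lactone on the same O3. With C6 at the acyl level the ketone is non-enolisable and survives oxidation, and O3 is never free under cationic conditions. The lactone must take up exactly one furyl group.

**13 from 11, 10 and 9.** The C15–O bond (hydroboration), the C6 lactone (oxidative lactonisation) and the O6–acetal bond (reductive opening) are undone. This returns to an acetal-protected homoallylic alcohol. The acetal must open so that the benzyl ether stays on O4.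

**9 from 4 with 5.** C2–C3 is cut. The allyl unit supplies C2, C1 and C15 and creates the C3 stereocentre under reagent control matched with the substrate. The addition must be anti to O4.

**4 from 3, 2 and 1.** No carbon–carbon bond is cut. The chiral pool supplies C3–C6 with the C4 stereocentre and the gem-dimethyl group, and one acetal differentiates the three hydroxyls.

## Other disconnections considered

**Alternative 1:** The cut is C1–C6, which opens ring A and makes C6 the ortho carbon of a phenol.

- **Forward step:** KOt-Bu in t-BuOH would turn A1 into its phenolate, and C6 would displace the C1 bromide (6-exo-tet C-alkylation) to give the spiro dienone A2.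
- **In its favour:** five cage carbons (C7–C11), the C10 methyl and the C11 oxygen come from a cheap arene. C6 becomes quaternary as ring A closes. O-alkylation would need an eight-membered ring.
- **Against it here:** the nucleophilic carbon sits beside quaternary C5 and the electrophile is a secondary α-bromo ester, so elimination and C1 epimerisation compete. Linear 2,4-dienones tend to dimerise. A2 is still two carbon–carbon bonds (C1–C9 and C8–C10) from the cage.
- **Structure:** the chosen plan has the full skeleton after step 18, whereas A2 needs further ring construction; the chosen plan is better here.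
- **Mechanism:** the alternative is anionic, so there is no question of where a hydride enters a delocalised cation and no endo/exo issue; it is the better of the two here.
- **Step economy:** the route to A1 should be shorter than the route to 29, but the steps after A2 are more numerous, so the two are about equal overall.

**Alternative 2:** The cuts are C8–C9 and C9–C10, the two cyclopropane bonds at C9.

- **Forward step:** NaH and heat would convert the tosylhydrazone A3 into a diazoalkane. This would add across C8=C10 to a 1-pyrazoline that loses N2 to give A4.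
- **In its favour:** two bonds and three rings form in one thermal, neutral step. C9 has no neighbouring hydrogen on C1 to shift. Both acetates at C15 and C11 are already in place, so little follows the key step.
- **Against it here:** A3 needs the spiro carbon C6 set against quaternary C1 and the C11 stereocentre, without a cycloaddition to do it. Nitrogen loss from the pyrazoline can also give alkenes. A4 as drawn has no oxygen at C3, so O3 would have to be carried in from the start or added by a late C–H oxidation.
- **Structure:** it forms two cage bonds where step 18 forms one; the alternative is better here.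
- **Mechanism:** a dipolar addition avoids both cation regiochemistry and the C11 inversion detour; the alternative is better here.
- **Step economy:** the end is shorter, but the route to A3 is the unsolved and probably longer part, so the chosen plan is the safer whole.

**Alternative 3:** The cuts are C1–C6, C7–C8 and C8–C9.

- **Forward step:** Co2(CO)8 would complex the alkyne of A5 and join alkyne C6–C7, alkene C1–C9 and CO (C8) to give the enone A6.
- **In its favour:** ring A and quaternary C1 form in one step. The oxolane tether fixes C15 cis to O3 exactly as the lactone does in the chosen plan (equal). A5 should be short from the same chiral pool, and the gem-dimethyl group beside the alkyne helps closure.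
- **Against it here:** a 1,7-enyne with a 1,1-disubstituted alkene is a demanding substrate. A6 has a ketone at C8, which is a cyclopropane CH in the target. C10, C11 and one methyl group are missing, and C6 is not yet quaternary. The ether bridge must later be cleaved into two acetates, which is harsher than reducing a lactone.
- **Structure:** the chosen cycloadduct 26 already holds all fifteen carbons and A6 holds twelve; the chosen plan is better.
- **Mechanism:** face selectivity is tether-controlled in both (equal).
- **Step economy:** the alternative is shorter before its key step (better) and clearly longer after it (worse).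

Key step: step 18

Remarks on the chemistry:
- 2-Bromo-3-methylfuran (14) is taken to be a purchasable building block.
- A 4-methoxybenzyl (PMB) ether is chosen for O4 because it arises directly from the acetal and can be removed oxidatively at the end beside three acetates.

## Route

Step 1
Reactants: 1 (R)-pantolactone
Product: 2 (2R)-3,3-dimethylbutane-1,2,4-triol
Conditions: LiAlH4, THF, 0 °C → reflux; H2O, NaOH
Reagents that add atoms: none
Why: Hydride reduction of the lactone to the diol; the carbinol centre (later C4) is not touched.

Step 2
Reactants: 2 (2R)-3,3-dimethylbutane-1,2,4-triol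
Product: 3 [(2R,4R)-2-(4-methoxyphenyl)-5,5-dimethyl-1,3-dioxan-4-yl]methanol
Conditions: 4-MeOC6H4CH(OMe)2, CSA (cat.), CH2Cl2, 25 °C
Reagents that add atoms: 4-methoxybenzaldehyde dimethyl acetal, COC(OC)c1ccc(OC)cc1
Why: Thermodynamic transacetalisation; an arylidene acetal prefers the six-membered dioxane across O4/O6 with aryl and CH2OH equatorial, which should leave only the C3 hydroxyl free.

Step 3
Reactants: 3 [(2R,4R)-2-(4-methoxyphenyl)-5,5-dimethyl-1,3-dioxan-4-yl]methanol
Product: 4 (2R,4R)-2-(4-methoxyphenyl)-5,5-dimethyl-1,3-dioxane-4-carbaldehyde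
Conditions: TEMPO (cat.), PhI(OAc)2, CH2Cl2, 25 °C
Reagents that add atoms: none
Why: Oxoammonium oxidation of a primary alcohol stops at the aldehyde in the absence of water and is mild enough to leave the α-alkoxy centre and the acetal alone.

Step 4
Reactants: 4 (2R,4R)-2-(4-methoxyphenyl)-5,5-dimethyl-1,3-dioxane-4-carbaldehyde; 5 allyl bromide
Product: 9 (1S)-1-[(2R,4R)-2-(4-methoxyphenyl)-5,5-dimethyl-1,3-dioxan-4-yl]but-3-en-1-ol, via allylmagnesium bromide 6 (not isolated), via B-allyldiisopinocampheylborane 7 (not isolated), via diisopinocampheylborinate ester 8 (not isolated)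
Conditions: 5, Mg, Et2O, 25 °C; (−)-Ipc2BOMe, 0 °C; 4, −78 °C; NaOH, H2O2, 25 °C
Reagents that add atoms: allyl bromide (5), C=CCBr
Why: Brown allylation through a closed chair transition state; the (−)-Ipc2B reagent should deliver allyl to the Si face of the aldehyde, which is also the face preferred by the Felkin–Anh/Cornforth model for an α-alkoxy aldehyde. C3 should therefore form as (S), anti to O4.

Step 5
Reactants: 9 (1S)-1-[(2R,4R)-2-(4-methoxyphenyl)-5,5-dimethyl-1,3-dioxan-4-yl]but-3-en-1-ol
Product: 10 (3R,4S)-3-[(4-methoxybenzyl)oxy]-2,2-dimethylhept-6-ene-1,4-diol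
Conditions: i-Bu2AlH (4 equiv), CH2Cl2, −78 → 0 °C; aq. potassium sodium tartrate
Reagents that add atoms: none
Why: Reductive opening of the arylidene acetal; aluminium should bind the less hindered O6, the C–O6 bond breaks and hydride reduces the oxocarbenium on O4. This leaves the PMB ether on the secondary O4 and frees the neopentyl C6 hydroxyl.

Step 6
Reactants: 10 (3R,4S)-3-[(4-methoxybenzyl)oxy]-2,2-dimethylhept-6-ene-1,4-diol
Product: 11 (4R,5S)-4-[(4-methoxybenzyl)oxy]-3,3-dimethyl-5-(prop-2-en-1-yl)oxolan-2-one
Conditions: TEMPO (cat.), PhI(OAc)2 (2.5 equiv), CH2Cl2, 25 °C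
Reagents that add atoms: none
Why: Oxidative lactonisation of a 1,4-diol (primary alcohol to aldehyde, five-membered lactol with O3, then lactone); C6 reaches the acyl level while O3 is masked.

Step 7
Reactants: 11 (4R,5S)-4-[(4-methoxybenzyl)oxy]-3,3-dimethyl-5-(prop-2-en-1-yl)oxolan-2-one
Product: 13 (4R,5S)-5-(3-hydroxypropyl)-4-[(4-methoxybenzyl)oxy]-3,3-dimethyloxolan-2-one, via B-alkyl-9-borabicyclononane adduct 12 (not isolated)
Conditions: 9-BBN, THF, 0 → 25 °C; H2O2, aq. NaHCO3, 0 °C
Reagents that add atoms: hydrogen peroxide, OO
Why: Anti-Markovnikov hydroboration–oxidation of the terminal alkene; 9-BBN does not reduce the lactone and the buffered oxidation avoids saponification.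

Step 8
Reactants: 13 (4R,5S)-5-(3-hydroxypropyl)-4-[(4-methoxybenzyl)oxy]-3,3-dimethyloxolan-2-one; 14 2-bromo-3-methylfuran
Product: 16 (3R,4S)-4,7-dihydroxy-3-[(4-methoxybenzyl)oxy]-2,2-dimethyl-1-(3-methylfuran-2-yl)heptan-1-one, via 3-methylfuran-2-yllithium 15 (not isolated)
Conditions: 14, n-BuLi, THF, −78 °C; 13, −78 → −40 °C; aq. NH4Cl
Reagents that add atoms: 2-bromo-3-methylfuran (14), Cc1ccoc1Br
Why: Bromine–lithium exchange followed by acyl substitution on the lactone; the tetrahedral lithium hemiketal persists in the cold, so only one furyl group should add. A further equivalent of 15 is spent on the free hydroxyl.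

Step 9
Reactants: 16 (3R,4S)-4,7-dihydroxy-3-[(4-methoxybenzyl)oxy]-2,2-dimethyl-1-(3-methylfuran-2-yl)heptan-1-one
Product: 17 (5S)-5-[(1R)-1-[(4-methoxybenzyl)oxy]-2,2-dimethyl-3-(3-methylfuran-2-yl)-3-oxopropyl]oxolan-2-one
Conditions: TEMPO (cat.), PhI(OAc)2 (2.5 equiv), CH2Cl2, 25 °C
Reagents that add atoms: none
Why: Second oxidative lactonisation, now of C15 onto O3; the acylfuran is electron-poor and the ketone has no α-hydrogen, so both should pass unchanged.

Step 10
Reactants: 17 (5S)-5-[(1R)-1-[(4-methoxybenzyl)oxy]-2,2-dimethyl-3-(3-methylfuran-2-yl)-3-oxopropyl]oxolan-2-one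
Product: 18 (5S)-5-[(1R)-3-hydroxy-1-[(4-methoxybenzyl)oxy]-2,2-dimethyl-3-(3-methylfuran-2-yl)propyl]oxolan-2-one (both C6 epimers)
Conditions: NaBH4, CeCl3·7H2O, MeOH, 0 → 25 °C
Reagents that add atoms: none
Why: Luche-type reduction of the hindered aryl ketone, chemoselective over the butyrolactone; the C6 configuration is irrelevant because C6 becomes sp2 in step 15.

Step 11
Reactants: 18 (5S)-5-[(1R)-3-hydroxy-1-[(4-methoxybenzyl)oxy]-2,2-dimethyl-3-(3-methylfuran-2-yl)propyl]oxolan-2-one
Product: 19 (5S)-5-[(1R)-2-(2-hydroxy-4-methyl-5-oxocyclopent-3-en-1-yl)-1-[(4-methoxybenzyl)oxy]-2-methylpropyl]oxolan-2-one (C6/C7 trans, both trans isomers)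
Conditions: ZnCl2, 1,4-dioxane–H2O, 85 °C
Reagents that add atoms: water, O
Why: Piancatelli rearrangement; the furfuryl cation takes up water at the free furan position, the ring opens and a conrotatory 4π electrocyclisation forms C6–C7 with the hydroxyl trans to the C6 substituent. The furan methyl ends on C10 next to the carbonyl C11.

Step 12
Reactants: 19 (5S)-5-[(1R)-2-(2-hydroxy-4-methyl-5-oxocyclopent-3-en-1-yl)-1-[(4-methoxybenzyl)oxy]-2-methylpropyl]oxolan-2-one
Product: 21 (5S)-5-[(1R)-2-(5-hydroxy-2,2-dimethoxy-3-methylcyclopent-3-en-1-yl)-1-[(4-methoxybenzyl)oxy]-2-methylpropyl]oxolan-2-one, via C7 trimethylsilyl ether ketal 20 (not isolated)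
Conditions: MeOSiMe3, TMSOTf (cat.), CH2Cl2, −78 → −40 °C; pyridine; K2CO3, MeOH, 0 °C
Reagents that add atoms: methoxytrimethylsilane, CO[Si](C)(C)C
Why: Silyl-triflate-catalysed ketalisation under aprotic cold conditions, which ketalises enones without shifting the double bond; the hydroxyl is silylated in passing and freed again by methanolysis.

Step 13
Reactants: 21 (5S)-5-[(1R)-2-(5-hydroxy-2,2-dimethoxy-3-methylcyclopent-3-en-1-yl)-1-[(4-methoxybenzyl)oxy]-2-methylpropyl]oxolan-2-one
Product: 22 (3E,5S)-3-(hydroxymethylidene)-5-[(1R)-2-(5-hydroxy-2,2-dimethoxy-3-methylcyclopent-3-en-1-yl)-1-[(4-methoxybenzyl)oxy]-2-methylpropyl]oxolan-2-one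
Conditions: LiN(i-Pr)2 (2.2 equiv), THF, −78 °C; HCO2Et, −78 → 0 °C; aq. NaH2PO4
Reagents that add atoms: ethyl formate, CCOC=O
Why: Crossed Claisen formylation of the lactone enolate; with C11 ketalised, C1 is the only enolisable carbon, and the buffered work-up spares the ketal.

Step 14
Reactants: 22 (3E,5S)-3-(hydroxymethylidene)-5-[(1R)-2-(5-hydroxy-2,2-dimethoxy-3-methylcyclopent-3-en-1-yl)-1-[(4-methoxybenzyl)oxy]-2-methylpropyl]oxolan-2-one
Product: 23 (E)-enol acetate of 22 (acetoxymethylidene lactone, C7 hydroxyl free)
Conditions: Ac2O (1.1 equiv), Et3N, CH2Cl2, −20 °C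
Reagents that add atoms: acetic anhydride, CC(=O)OC(C)=O
Why: O-acylation of the vinylogous acid as its ammonium enolate, much faster than acylation of the hindered C7 alcohol; the E isomer (acetoxy anti to the lactone carbonyl) is the less dipolar and should predominate.

Step 15
Reactants: 23 (E)-enol acetate of 22
Product: 26 Diels–Alder adduct: lactone-bridged 7,7-dimethoxynorbornene C9 exo acetate, via C7 sulfamate ester 24 (not isolated), via cyclopentadienone ketal triene 25 (not isolated)
Conditions: Burgess reagent, PhMe (2 mM), 25 → 90 °C
Reagents that add atoms: none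
Why: Burgess dehydration is a syn elimination and the trans alcohol has H6 cis to the C7 oxygen, so diene 25 forms; it cannot isomerise because C11 carries no hydrogen. The intramolecular Diels–Alder reaction then joins C6–C1 and C10–C9: the lactone forces C15 cis to O3, the carbonyl-endo/tether-exo transition state places C15 under the new C7=C8 bond, and the E alkene carries the acetoxy group to the exo face of C9.

Step 16
Reactants: 26 Diels–Alder adduct (C9 exo acetate)
Product: 27 lactone-bridged 7,7-dimethoxynorbornene C9 exo alcohol
Conditions: K2CO3, MeOH, 0 °C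
Reagents that add atoms: none
Why: Base-catalysed transesterification of the acetate; the cold, weakly basic medium is chosen to keep the C9 alkoxide concentration low and so avoid retro-aldol cleavage of C1–C9.

Step 17
Reactants: 27 lactone-bridged 7,7-dimethoxynorbornene C9 exo alcohol; 28 4-bromobenzenesulfonyl chloride
Product: 29 lactone-bridged 7,7-dimethoxynorbornene C9 exo brosylate (C4 PMB ether)
Conditions: 28, Et3N, Me3N·HCl (cat.), CH2Cl2, 0 → 25 °C
Reagents that add atoms: 4-bromobenzenesulfonyl chloride (28), O=S(=O)(Cl)c1ccc(Br)cc1
Why: Sulfonylation through the small, reactive sulfonylammonium species, which suits crowded secondary alcohols and avoids forming the free alkoxide.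

Step 18
Reactants: 29 lactone-bridged 7,7-dimethoxynorbornene C9 exo brosylate
Product: 30 lactone-bridged nortricyclane C11 dimethyl ketal (C4 PMB ether)
Conditions: NaBH4 (1.8 M), diglyme–H2O (65:35), 60 °C; aq. NaHSO4
Reagents that add atoms: none
Why: The exo C9–O bond ionises with rear-side assistance from the C7=C8 π bond (homoallyl participation) to give the delocalised norbornenyl/nortricyclyl cation, which borohydride quenches at C7. The closest known reaction type is the solvolysis of exo-5-norbornen-2-yl arenesulfonates to nortricyclyl products and the borohydride trapping of that cation to nortricyclene in aqueous diglyme. The cyclopropane C8–C9–C10 closes in a 3-exo-tet mode, with C8 attacking C9 from the endo face as the exo sulfonate leaves. C9 is set by inversion, since C8 enters anti to the leaving group, and C8 by the bicyclic frame, which allows bonding only on its endo face; C7 becomes CH2. The step needs hydride capture at C7 and not at C9 or C10, and π participation rather than fragmentation of C10–C11 or capture by water. C9 is screened by quaternary C1 and C10 is tertiary and flanked by the ketal, so secondary C7 is the open, cyclopropyl-stabilised terminus; the exo leaving group is antiperiplanar to the alkene bridge and not to C10–C11, which disfavours ketal-assisted fragmentation, and concentrated borohydride should outrun water. Quaternary C1 rules out hydride shifts, the lactone keeps O15 and O3 from trapping the cation, and the acidic work-up should reclose any lactone opened by the basic medium.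

Step 19
Reactants: 30 lactone-bridged nortricyclane C11 dimethyl ketal
Product: 31 lactone-bridged nortricyclan-11-one (C4 PMB ether)
Conditions: 1 M HCl, THF, 25 °C
Reagents that add atoms: water, O
Why: Acid hydrolysis of the ketal; the oxocarbenium at C11 is cyclopropylcarbinyl-stabilised, so mild acid should suffice and the PMB ether and lactone remain.

Step 20
Reactants: 31 lactone-bridged nortricyclan-11-one
Product: 32 C11 alcohol with the hydroxyl on the C1 side (11-epi)
Conditions: NaBH4, MeOH, 0 °C
Reagents that add atoms: none
Why: Hydride addition from the open C7 side of the carbonyl, away from quaternary C1 and its C2 methylene; this gives the hydroxyl on the C1 side, the epimer needed for inversion in step 22.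

Step 21
Reactants: 32 C11 alcohol (hydroxyl on the C1 side)
Product: 33 C11 mesylate (sulfonate on the C1 side)
Conditions: MsCl, Et3N, CH2Cl2, −20 °C
Reagents that add atoms: methanesulfonyl chloride, CS(=O)(=O)Cl
Why: Mesylation via sulfene, which is small enough for an alcohol flanked by two quaternary carbons.

Step 22
Reactants: 33 C11 mesylate
Product: 34 C11 acetate with the acetoxy group on the C7 side (target configuration), lactone intact
Conditions: KOAc, AcOH, 45 °C
Reagents that add atoms: potassium acetate, CC(=O)[O-].[K+]
Why: Buffered SN1 acetolysis through the nortricyclyl (cyclopropylcarbinyl) cation; acetate should enter C11 from the open C7 face, opposite the departing mesylate, giving net inversion. The lactone carbonyl cannot reach the cation and the low temperature spares the PMB ether.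

Step 23
Reactants: 34 C11 acetate lactone
Product: 35 triol (C15, C3 and C11 hydroxyls free, C4 PMB ether)
Conditions: LiAlH4, THF, 0 → 25 °C
Reagents that add atoms: none
Why: Hydride reduction opens the lactone to the C15 and C3 alcohols and cleaves the acetate; no stereocentre is affected.

Step 24
Reactants: 35 triol
Product: 36 C15, C3, C11 triacetate C4 PMB ether
Conditions: Ac2O, DMAP, Et3N, CH2Cl2, 25 °C
Reagents that add atoms: acetic anhydride, CC(=O)OC(C)=O
Why: DMAP-catalysed acetylation of all three free hydroxyls; O4 is masked, so no selectivity between O3 and O4 is required.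

Step 25
Reactants: 36 triacetate PMB ether
Product: 37 target triacetate (CNP0197219.1)
Conditions: DDQ, CH2Cl2–pH 7 buffer, 0 → 25 °C
Reagents that add atoms: none
Why: Oxidative cleavage of the PMB ether under neutral conditions, which should free O4 without moving the neighbouring C3 acetate and without touching the cyclopropane.

## Compound list

1 | (R)-pantolactone | CC1(C)COC(=O)[C@@H]1O | starting material
2 | (2R)-3,3-dimethylbutane-1,2,4-triol | OC[C@H](O)C(C)(C)CO | intermediate
3 | [(2R,4R)-2-(4-methoxyphenyl)-5,5-dimethyl-1,3-dioxan-4-yl]methanol | OC[C@@H]1O[C@H](c2ccc(OC)cc2)OCC1(C)C | intermediate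
4 | (2R,4R)-2-(4-methoxyphenyl)-5,5-dimethyl-1,3-dioxane-4-carbaldehyde | O=C[C@@H]1O[C@H](c2ccc(OC)cc2)OCC1(C)C | intermediate
5 | allyl bromide | C=CCBr | starting material
6 | allylmagnesium bromide | C=CC[Mg]Br | intermediate
7 | (−)-B-allyldiisopinocampheylborane | C=CCB([C@@H]1C[C@@H]2C[C@H]([C@H]1C)C2(C)C)[C@@H]1C[C@@H]2C[C@H]([C@H]1C)C2(C)C | intermediate
8 | diisopinocampheylborinate ester of 9 | C=CC[C@H](OB([C@@H]1C[C@@H]2C[C@H]([C@H]1C)C2(C)C)[C@@H]1C[C@@H]2C[C@H]([C@H]1C)C2(C)C)[C@@H]1O[C@H](c2ccc(OC)cc2)OCC1(C)C | intermediate
9 | (1S)-1-[(2R,4R)-2-(4-methoxyphenyl)-5,5-dimethyl-1,3-dioxan-4-yl]but-3-en-1-ol | C=CC[C@H](O)[C@@H]1O[C@H](c2ccc(OC)cc2)OCC1(C)C | intermediate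
10 | (3R,4S)-3-[(4-methoxybenzyl)oxy]-2,2-dimethylhept-6-ene-1,4-diol | C=CC[C@H](O)[C@H](OCc1ccc(OC)cc1)C(C)(C)CO | intermediate
11 | (4R,5S)-4-[(4-methoxybenzyl)oxy]-3,3-dimethyl-5-(prop-2-en-1-yl)oxolan-2-one | C=CC[C@@H]1OC(=O)C(C)(C)[C@H]1OCc2ccc(OC)cc2 | intermediate
12 | B-alkyl-9-borabicyclo[3.3.1]nonane adduct of 11 | C1CCC2CCCC1B2CCC[C@@H]3OC(=O)C(C)(C)[C@H]3OCc4ccc(OC)cc4 | intermediate
13 | (4R,5S)-5-(3-hydroxypropyl)-4-[(4-methoxybenzyl)oxy]-3,3-dimethyloxolan-2-one | OCCC[C@@H]1OC(=O)C(C)(C)[C@H]1OCc2ccc(OC)cc2 | intermediate
14 | 2-bromo-3-methylfuran | Cc1ccoc1Br | starting material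
15 | 3-methylfuran-2-yllithium | [Li]c1occc1C | intermediate
16 | (3R,4S)-4,7-dihydroxy-3-[(4-methoxybenzyl)oxy]-2,2-dimethyl-1-(3-methylfuran-2-yl)heptan-1-one | OCCC[C@H](O)[C@H](OCc1ccc(OC)cc1)C(C)(C)C(=O)c1occc1C | intermediate
17 | (5S)-5-[(1R)-1-[(4-methoxybenzyl)oxy]-2,2-dimethyl-3-(3-methylfuran-2-yl)-3-oxopropyl]oxolan-2-one | O=C1CC[C@H](O1)[C@H](OCc2ccc(OC)cc2)C(C)(C)C(=O)c2occc2C | intermediate
18 | furyl carbinol from 17 (both C6 epimers) | O=C1CC[C@H](O1)[C@H](OCc2ccc(OC)cc2)C(C)(C)C(O)c2occc2C | intermediate
19 | trans-4-hydroxy-2-methyl-5-substituted cyclopent-2-enone lactone (both trans isomers at C6/C7) | O=C1CC[C@H](O1)[C@H](OCc2ccc(OC)cc2)C(C)(C)C2C(O)C=C(C)C2=O | intermediate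
20 | C7 trimethylsilyl ether of the C11 dimethyl ketal | O=C1CC[C@H](O1)[C@H](OCc2ccc(OC)cc2)C(C)(C)C2C(O[Si](C)(C)C)C=C(C)C2(OC)OC | intermediate
21 | C7 hydroxy C11 dimethyl ketal lactone | O=C1CC[C@H](O1)[C@H](OCc2ccc(OC)cc2)C(C)(C)C2C(O)C=C(C)C2(OC)OC | intermediate
22 | (E)-3-(hydroxymethylidene) lactone of 21 | O=C1/C(=C/O)C[C@H](O1)[C@H](OCc2ccc(OC)cc2)C(C)(C)C2C(O)C=C(C)C2(OC)OC | intermediate
23 | (E)-3-(acetoxymethylidene) lactone, C7 hydroxyl free | O=C1/C(=C/OC(C)=O)C[C@H](O1)[C@H](OCc2ccc(OC)cc2)C(C)(C)C2C(O)C=C(C)C2(OC)OC | intermediate
24 | C7 N-(methoxycarbonyl)sulfamate ester of 23 (as its triethylammonium salt) | O=C1/C(=C/OC(C)=O)C[C@H](O1)[C@H](OCc2ccc(OC)cc2)C(C)(C)C2C(OS(=O)(=O)NC(=O)OC)C=C(C)C2(OC)OC | intermediate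
25 | 5,5-dimethoxy-4-methylcyclopenta-1,3-dien-1-yl triene (lactone-tethered cyclopentadienone ketal) | O=C1/C(=C/OC(C)=O)C[C@H](O1)[C@H](OCc2ccc(OC)cc2)C(C)(C)C2=CC=C(C)C2(OC)OC | intermediate
26 | Diels–Alder adduct: norbornene (bridgeheads C6, C10; C7=C8; C11(OMe)2) fused to ring A, C15 lactone carbonyl endo and bridged to O3, C9 exo acetate, C4 PMB ether | O=C(O4)[C@]12C[C@H]4[C@H](OCc6ccc(OC)cc6)C(C)(C)[C@]13C=C[C@](C)([C@H]2OC(C)=O)C3(OC)OC | intermediate
27 | C9 exo alcohol of the lactone-bridged 7,7-dimethoxynorbornene | O=C(O4)[C@]12C[C@H]4[C@H](OCc6ccc(OC)cc6)C(C)(C)[C@]13C=C[C@](C)([C@H]2O)C3(OC)OC | intermediate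
28 | 4-bromobenzenesulfonyl chloride | O=S(=O)(Cl)c1ccc(Br)cc1 | starting material
29 | lactone-bridged 7,7-dimethoxynorbornene C9 exo brosylate, C4 PMB ether | O=C(O4)[C@]12C[C@H]4[C@H](OCc6ccc(OC)cc6)C(C)(C)[C@]13C=C[C@](C)([C@H]2OS(=O)(=O)c7ccc(Br)cc7)C3(OC)OC | intermediate
30 | lactone-bridged nortricyclane C11 dimethyl ketal, C4 PMB ether | O=C(O4)[C@]12C[C@H]4[C@H](OCc6ccc(OC)cc6)C(C)(C)[C@]13C[C@@H]5[C@H]2[C@]5(C)C3(OC)OC | intermediate
31 | lactone-bridged nortricyclan-11-one | O=C(O4)[C@]12C[C@H]4[C@H](OCc6ccc(OC)cc6)C(C)(C)[C@]13C[C@@H]5[C@H]2[C@]5(C)C3=O | intermediate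
32 | C11 alcohol, hydroxyl on the C1 side (11-epi) | O=C(O4)[C@]12C[C@H]4[C@H](OCc6ccc(OC)cc6)C(C)(C)[C@]13C[C@@H]5[C@H]2[C@]5(C)[C@@H]3O | intermediate
33 | C11 mesylate, sulfonate on the C1 side | O=C(O4)[C@]12C[C@H]4[C@H](OCc6ccc(OC)cc6)C(C)(C)[C@]13C[C@@H]5[C@H]2[C@]5(C)[C@@H]3OS(C)(=O)=O | intermediate
34 | C11 acetate, acetoxy on the C7 side, lactone intact | O=C(O4)[C@]12C[C@H]4[C@H](OCc6ccc(OC)cc6)C(C)(C)[C@]13C[C@@H]5[C@H]2[C@]5(C)[C@H]3OC(C)=O | intermediate
35 | C15, C3, C11 triol, C4 PMB ether | OC[C@]12C[C@H](O)[C@H](OCc4ccc(OC)cc4)C(C)(C)[C@]13C[C@@H]1[C@H]2[C@]1(C)[C@H]3O | intermediate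
36 | C15, C3, C11 triacetate, C4 PMB ether | CC(=O)OC[C@]12C[C@H](OC(C)=O)[C@H](OCc4ccc(OC)cc4)C(C)(C)[C@]13C[C@@H]1[C@H]2[C@]1(C)[C@H]3OC(C)=O | intermediate
37 | target triacetate with free C4 hydroxyl (CNP0197219.1) | CC(=O)OC[C@]12C[C@H](OC(C)=O)[C@H](O)C(C)(C)[C@]13C[C@@H]1[C@H]2[C@]1(C)[C@H]3OC(C)=O | target

## Step count and least certain steps

Total step count: 25. Longest linear sequence: 25 steps, from 1 to 37; 5, 14 and 28 enter as purchased reagents.

**Step 18 (key step).** The most likely failure is misdirected capture of the delocalised cation: hydride transfer to C9 or to the tertiary C10, or loss of the C10–C11 bond with ketal assistance. Ionisation may also be slow, because the lactone carbonyl and the ketal both withdraw electron density, and slow ionisation gives borohydride time to attack the lactone. The fallback avoids the cation altogether and closes the cyclopropane by carbene insertion. It sets out from 27. Diimide would saturate the strained C7=C8 bond without touching the PMB ether to give the norbornane C9 alcohol F1. Dess–Martin periodinane would give the C9 ketone F2, and TsNHNH2 its tosylhydrazone F3. Aprotic Bamford–Stevens decomposition (NaH, diglyme, 160 °C) would generate the norbornan-2-ylidene-type carbene. Its 1,3-insertion into the endo C8–H bond is the reaction that turns camphor-type tosylhydrazones into tricyclenes. Since C1 has no hydrogen to shift, this should lead back to the route at 30.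

**Step 15.** Two things may go wrong. The cycloaddition may close through the other diastereomeric mode (tether endo, lactone carbonyl exo). That mode fits the relaxed shape of the bridged lactone better and avoids the contact between the exo acetoxy group and a ketal methoxy group. Alternatively, the diene may dimerise faster than it cyclises. The fallback changes the diene from the ketal to the free cyclopentadienone, which is planar and small at C11 and more reactive. It sets out from 23. Mild acid (wet silica, oxalic acid) would hydrolyse the allylic ketal to the hydroxy enone F4. MsCl and Et3N at high dilution would eliminate through the C6 enolate to the cyclopentadienone F5. F5 should cycloadd at room temperature to the bridging ketone F6. The strained C11 carbonyl of F6 ketalises readily (HC(OMe)3, MeOH, TsOH), which returns to the route at 26.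

**Step 11.** The furfuryl cation at C6 may fragment: the C4–C5 bond can break with assistance from the O4 lone pair, a Grob or retro-Prins type loss. The neopentyl carbinol may also simply fail to rearrange. The fallback avoids the cation. It sets out from 18. The carbinol would be converted into its imidazolyl thiocarbonate F7 and reduced with Bu3SnH and AIBN (Barton–McCombie) to the 2-alkyl-3-methylfuran F8. Oxidative opening of the furan (NBS, NaHCO3, aqueous acetone) would give the (Z)-keto-enal F9. Intramolecular aldol addition of the C6 enolate to the C7 aldehyde under mild base closes the same hydroxycyclopentenone, returning to the route at 19.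

**Step 17 (with step 16).** Sulfonylation of an exo alcohol flanked by two quaternary carbons and a ketal methoxy group may stall. The preceding deacetylation may also trigger retro-aldol cleavage of C1–C9 through the alkoxide. The fallback puts the sulfonate on before the cycloaddition, while the oxygen is still on a flat enol. It sets out from 22. BsCl and Et3N would give the (E)-enol brosylate F10. Burgess dehydration would give its diene F11, which would cyclise as in step 15 and return to the route directly at 29, with steps 14, 16 and 17 no longer needed.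

**Step 22.** The delocalised cation may be captured at a cyclopropane carbon, giving ring-opened homoallylic acetates, or from the wrong face; the PMB ether may also be lost in acid. The fallback replaces ionisation by thermodynamic hydride equilibration. It sets out from 31. Meerwein–Ponndorf–Verley reduction under equilibrating conditions (Al(O-i-Pr)3, i-PrOH, a little acetone, reflux) should favour the less crowded alcohol F11b, written below as F12, with the hydroxyl on the C7 side. LiAlH4 reduction of the C11 alcohol F12 would then return to the route at 35.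

**Step 5.** The acetal may open with the wrong regiochemistry if the neighbouring C3 aluminium alkoxide directs cleavage of the C–O4 bond. The fallback removes the acetal and reprotects. It sets out from 9. Aqueous acetic acid would give the triol F13. TEMPO and PhI(OAc)2 would lactonise its only primary alcohol onto O3 to give the hydroxy lactone F14. 4-Methoxybenzyl trichloroacetimidate with catalytic acid would then protect O4 and return to the route at 11.

## Further compounds

F1 | step 18 | norbornane C9 exo alcohol (C7–C8 saturated), lactone, C11 dimethyl ketal, C4 PMB ether | O=C(O4)[C@]12C[C@H]4[C@H](OCc6ccc(OC)cc6)C(C)(C)[C@]13CC[C@](C)([C@H]2O)C3(OC)OC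
F2 | step 18 | norbornan-9-one (C9 ketone) | O=C(O4)[C@]12C[C@H]4[C@H](OCc6ccc(OC)cc6)C(C)(C)[C@]13CC[C@](C)(C2=O)C3(OC)OC
F3 | step 18 | C9 tosylhydrazone | O=C(O4)[C@]12C[C@H]4[C@H](OCc6ccc(OC)cc6)C(C)(C)[C@]13CC[C@](C)(C2=NNS(=O)(=O)c7ccc(C)cc7)C3(OC)OC
F4 | step 15 | hydroxy enone with (E)-acetoxymethylidene lactone | O=C1/C(=C/OC(C)=O)C[C@H](O1)[C@H](OCc2ccc(OC)cc2)C(C)(C)C2C(O)C=C(C)C2=O
F5 | step 15 | lactone-tethered 2,5-disubstituted cyclopentadienone | O=C1/C(=C/OC(C)=O)C[C@H](O1)[C@H](OCc2ccc(OC)cc2)C(C)(C)C2=CC=C(C)C2=O
F6 | step 15 | lactone-bridged norbornen-11-one C9 exo acetate | O=C(O4)[C@]12C[C@H]4[C@H](OCc6ccc(OC)cc6)C(C)(C)[C@]13C=C[C@](C)([C@H]2OC(C)=O)C3=O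
F7 | step 11 | C6 imidazolyl thiocarbonate of 18 | O=C1CC[C@H](O1)[C@H](OCc2ccc(OC)cc2)C(C)(C)C(OC(=S)n2ccnc2)c2occc2C
F8 | step 11 | 2-alkyl-3-methylfuran (C6 methylene) | O=C1CC[C@H](O1)[C@H](OCc2ccc(OC)cc2)C(C)(C)Cc2occc2C
F9 | step 11 | (Z)-3-methyl-4-oxoalk-2-enal (opened furan) | O=C1CC[C@H](O1)[C@H](OCc2ccc(OC)cc2)C(C)(C)CC(=O)/C(C)=C\C=O
F10 | step 17 | (E)-enol brosylate of 22 | O=C1/C(=C/OS(=O)(=O)c3ccc(Br)cc3)C[C@H](O1)[C@H](OCc2ccc(OC)cc2)C(C)(C)C2C(O)C=C(C)C2(OC)OC
F11 | step 17 | cyclopentadienone ketal triene with enol brosylate | O=C1/C(=C/OS(=O)(=O)c3ccc(Br)cc3)C[C@H](O1)[C@H](OCc2ccc(OC)cc2)C(C)(C)C2=CC=C(C)C2(OC)OC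
F12 | step 22 | C11 alcohol with the hydroxyl on the C7 side, lactone intact | O=C(O4)[C@]12C[C@H]4[C@H](OCc6ccc(OC)cc6)C(C)(C)[C@]13C[C@@H]5[C@H]2[C@]5(C)[C@H]3O
F13 | step 5 | (3R,4S)-2,2-dimethylhept-6-ene-1,3,4-triol | C=CC[C@H](O)[C@H](O)C(C)(C)CO
F14 | step 5 | (4R,5S)-4-hydroxy-3,3-dimethyl-5-(prop-2-en-1-yl)oxolan-2-one | C=CC[C@@H]1OC(=O)C(C)(C)[C@H]1O
A1 | alternative 1 | phenol α-bromo ester with ring A acetonide | COC(=O)C(Br)C[C@@H]1OC(C)(C)O[C@@H]1C(C)(C)c1cccc(C)c1O
A2 | alternative 1 | spiro[5.5] cyclohexa-2,4-dienone with ring A acetonide and C1 ester | COC(=O)[C@@H]1C[C@H](OC3(C)C)[C@H](O3)C(C)(C)[C@]12C=CC=C(C)C2=O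
A3 | alternative 2 | C9 aldehyde tosylhydrazone on the spirocyclopentene | CC(=O)OC[C@]1(C=NNS(=O)(=O)c2ccc(C)cc2)CC[C@H](O[Si](C)(C)C(C)(C)C)C(C)(C)[C@]13CC=C(C)[C@H]3OC(C)=O
A4 | alternative 2 | nortricyclane with C15 and C11 acetates and C4 silyl ether | CC(=O)OC[C@]12CC[C@H](O[Si](C)(C)C(C)(C)C)C(C)(C)[C@]13C[C@@H]1[C@H]2[C@]1(C)[C@H]3OC(C)=O
A5 | alternative 3 | oxolane-tethered 1,7-enyne (3-methyleneoxolane with terminal alkyne) | C=C1CO[C@@H](C1)[C@H](O[Si](C)(C)C(C)(C)C)C(C)(C)C#C
A6 | alternative 3 | oxa-bridged ring A fused cyclopentenone (C8 ketone) | C(O3)[C@]12C[C@H]3[C@H](O[Si](C)(C)C(C)(C)C)C(C)(C)C1=CC(=O)C2
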